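## The problem

The target is a 23-membered ansa lactam in which a seventeen-carbon chain (C1, the amide carbonyl, to C17, the aryl ketone) bridges the nitrogen on C2 and the acyl carbon on C5 of a 6,8-dihydroxy-7-methyl-1,4-naphthoquinone, while a δ-lactone is fused onto the chain through the C11 oxygen and a one-carbon branch (C18) on C14. The chain carries nine contiguous stereocentres, C6 to C14 (6R,7R,8R,9S,10S,11R,12S,13S,14R), in the relative order anti, anti, syn, anti, syn, anti, syn, anti, and three alkenes of fixed geometry (2Z, 4E, 15Z). C6, C7, C9 and C10 have no neighbour that could direct them and need absolute control from a catalyst, after which C8 is defined simply by telling the two chain ends apart. The methyl-bearing C10 and C12 bias additions to the C11 and C13 carbonyls in the Felkin sense, which is the sense required, and C14 must come out anti to C13 in the same bond formation. The lactone is the most fragile part: C14–H is α to the lactone carbonyl and γ to the C15–C17 enone, and C13–OH is β to that carbonyl, so base, fluoride or hot acid invite epimerisation, alkene migration or elimination; the (Z)-enone, the (2Z,4E)-dienamide, the aminoquinone and the free phenols call for equally mild final steps. The hexasubstituted benzenoid ring must be built with every substituent in a defined place and joined to C17 between a phenol oxygen and a peri substituent. The feature that allows a short entry is the C6–C10 segment: Me, OH, Me, OH, Me with anti C6/C7, anti C9/C10 and an anti C7/C9 diol is pseudo-C2-symmetric about C8, so both halves can be made at once from an achiral three-carbon diol.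

## Retrosynthesis

**Lactone last.** The C18–O bond of the lactone in 48 is cut back to pentaol 45, in which C18 is a primary alcohol. Carrying the lactone through an aryllithium addition, an ester hydrolysis and a lactamisation would expose the doubly activated C14–H to base; making it last under near-neutral oxidation avoids that. The forward reaction must oxidise one primary alcohol in the presence of four secondary ones; only the C11 hydroxyl can then close a six-membered lactol.

**Protecting groups and quinone.** 45 comes from quinone 44 by one aqueous acid treatment, and 44 from the 1,4-dimethoxynaphthalene 43. All chain oxygens sit in acid-labile groups (two acetonides, one triethylsilyl ether) and the phenols in methoxymethyl ethers, so no fluoride or base is needed after the macrocycle exists.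

**Amide bond N–C1.** 43 is opened to amino acid 42. Closing the ring at the amide with an electron-rich naphthylamine is the classical closure for this class. Closing at C17–arene would demand an organometallic step on the whole molecule. The forward reaction must activate a (2Z)-dienoic acid without isomerising it and under high dilution.

**C17–C5(arene).** 42 derives from keto acid 41, which derives through acid 40 from carbinol 39, the adduct of aldehyde 24 and aryllithium 38, itself made from bromide 37. This cut splits the molecule into two halves of similar size. The arene carbon is flanked by two oxygen substituents and is better as a nucleophile than as a Friedel–Crafts position on a sensitive chain; an aldehyde is the one electrophile that outruns the C1 ester at low temperature.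

**Arene.** 37 is traced through carbamate 36, amine 35, chloride 33 and quinone 31 to chloronaphthoquinone 30, the Diels–Alder product of vinylketene acetal 27 and dichloroquinone 28. The chlorine fixes the regiochemistry of the cycloaddition and later becomes the handle for nitrogen. The precursors are a β-keto ester (25) and a commodity quinone.

**The two (Z)-trisubstituted alkenes.** Aldehyde 24 is reached from 23, 22, 21 and aldehyde 19 with the same phosphonate 20 used twice. Carrying C3 as an N-methoxy-N-methylamide and C17 as an ester lets one hydride reduction deliver a C3 aldehyde and a C17 alcohol, so the two ends are never confused. Each olefination is asked for Z selectivity on an acyclic substrate.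

**C13–C14 and C11–C12.** 19 comes from diol 17, made from alcohol 15 and vinyl carbonate 16; 15 comes through silyl ether 13 from 12, made from alcohol 11 and acetate 2. Each cut removes two stereocentres and uses an alcohol directly as the aldehyde equivalent, so the α-stereogenic aldehydes 10 and 14 are never isolated. The second addition must bring an oxygenated carbon (C18), which a plain crotyl donor cannot; the carbonate 16 does.

**Telling the chain ends apart.** 11 comes from 9, 8 and 7, and 7 from iodoether 5 and acrylamide 6. In 5 one vinyl group is masked as an iodomethyl tetrahydropyran, so the free one can be turned into the ozone-resistant enamide that fixes C5 and the C4=C5 position; zinc then releases the other vinyl group for cleavage to C11.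

**Key disconnection.** 5 comes from diol 4, and 4 from 2-methylpropane-1,3-diol 1 and two molecules of 2 by cutting C6–C7 and C9–C10 at once. This removes four stereocentres in the first step and avoids 2-methylmalondialdehyde. The forward reaction needs catalyst control at both carbinols and anti selectivity in both additions.

## Roads not taken

**Alternative 1:** Ramberg–Bäcklund ring contraction. The C4=C5 bond is cut inside the ring: the macrocycle is first closed as the 24-membered C4–SO2–C5 sulfone A2, which is halogenated at C4 and deprotonated at C5 (KOH on alumina, CBr2F2); the episulfone loses SO2 to give dienamide A1. Its merits are that the isomerisation-prone diene is made last, that C4 and C5 arrive as simple CH2–S units, and that no (2Z)-dienoic acid has to be activated for lactamisation. On those points it is better than the chosen plan, which needs an enamide detour and a selective ozonolysis three times over. Its weak points for this target are the hydroxide medium in the presence of the δ-lactone and its β-silyloxy group, the lack of assured E geometry for the new alkene in a large ring, and the risk that the allylic anion at C4 scrambles the (2Z) alkene. It also leaves the stereochemical problem of C6–C14 untouched. The chosen plan sets against it alkene geometries fixed by cross-metathesis and two Z-selective olefinations on open-chain compounds, and four stereocentres in the first step.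

**Alternative 2:** Danheiser benzannulation for the benzenoid ring. Irradiation of aryl diazo ketone A4 gives, by Wolff rearrangement, an aryl(alkoxymethyl)ketene that combines with siloxyalkyne A5 by [2+2] addition, four-electron ring opening and six-electron closure to naphthol A3. Its merit is real: all six substituents are placed in one step with regiochemistry dictated by mechanism, the C5 carbon substituent is built in, and the two phenol oxygens emerge differentiated. In regiocontrol it is better than the arene sequence chosen here, whose late bromination (step 24) is the weakest arene step. Its costs are the diazo ketone and siloxyalkyne preparations, a photochemical step, and a C5 substituent at the alcohol oxidation level, so the union with the chain must be reversed (aryl aldehyde plus alkenyl metal). It says nothing about the ansa chain and could be grafted onto the chosen plan. The chosen arene route sets against it inexpensive Diels–Alder chemistry and a bromide that is lithiated directly.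

**Alternative 3:** Anionic Fries contraction. The C17–C5(arene) bond is formed inside a ring: the 25-membered aryl (Z)-enoate macrolactone A7, iodinated at C5, is N-deprotonated and treated with t-BuLi, and the aryllithium attacks the neighbouring ester in a 1,3 O-to-C acyl shift to give ketone A6. Its merits are that the most hindered bond is made intramolecularly, the C6 phenol is released in the same step, no (Z)-enal and no C17 oxidation are needed, and ortho-iodination of a phenol is regiochemically cleaner than the bromination used here. Its weak points are t-BuLi on a complete macrocycle that holds a (Z)-enoate with an acidic γ-hydrogen at C14 and an amide N–H, and a lactone that must still be made afterwards. In step count the two plans are similar. The chosen plan puts the organolithium step on two fragments, where failure costs less material, and accepts a separate oxidation in return.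

Key step: step 1

Assumption: (R)-SEGPHOS is taken to give the (3R,4R,6R,7R) diol 4, by analogy with the known sense of this catalyst family on simple primary alcohols. If the antipode results, the ligand enantiomers in steps 1, 7 and 10 are exchanged and nothing else changes.

Conventions: ansa carbons are numbered C1–C17 as above; C18 is the carbon on C14 that ends as the lactone carbonyl; arene positions are those of the naphthalene (N on C2, ansa carbon on C5). Unless a name says otherwise, every stereocentre of an intermediate has the configuration of the same carbon in the target. In the iridium-catalysed couplings of steps 1, 7 and 10 the carbonyl stage is generated and consumed at the metal within the catalytic cycle; like the crotyl iridium species it is described in the Why lines and is not counted as a separate compound of those steps.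

## Route

Step 1
Reactants: 1 2-methylpropane-1,3-diol; 2 but-3-en-2-yl acetate (racemic; two molecules are consumed per molecule of 1, used in excess)
Product: 4 (3R,4R,6R,7R)-3,5,7-trimethylnona-1,8-diene-4,6-diol, via mono-crotylated diol 3 (not isolated)
Conditions: [Ir(cod)Cl]2 (cat.), (R)-SEGPHOS, 4-cyano-3-nitrobenzoic acid, Cs2CO3 (substoichiometric), THF, H2O (additive), 70 °C
Reagents that add atoms: but-3-en-2-yl acetate, the second molecule of 2 (CC(OC(C)=O)C=C)
Why: In the flask [Ir(cod)Cl]2, the bisphosphine, the nitrobenzoic acid and 2 give an ortho-cyclometalated trivalent iridium π-crotyl C,O-benzoate; its alkoxide with 1 undergoes β-hydride elimination to the aldehyde, base removes the hydride to give monovalent iridium, and this ionises another molecule of 2, so no external oxidant or reductant is needed and the aldehyde is consumed as it forms. The (E)-σ-crotyl iridium species adds to the bound aldehyde through a closed chair transition state, which forms C6–C7 and then, with a second molecule of 2, C9–C10 with methyl and hydroxyl anti. The ligand decides which aldehyde face is attacked, so C7 and C6 and, in the second event on mono-adduct 3, C9 and C10 are all set by the catalyst with nothing asked of the substrate. Because two catalyst-controlled additions occur on one molecule, the minor enantiomer of the first is diverted into a diastereomer of 4 that chromatography removes, so the enantiomeric purity of 4 should exceed that of a single crotylation. The step needs primary-over-secondary alcohol dehydrogenation, secured because the homoallylic secondary alcohols formed are dehydrogenated far more slowly, and branched rather than linear crotyl transfer, secured by the allylic transposition in the addition of the σ-crotyl species. The closest known reaction type is the iridium-catalysed transfer-hydrogenative anti-crotylation of primary alcohols, including its two-directional use on 1,3-diols. No ring is closed, and C8, flanked by two identical arms, is not yet a stereocentre.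

Step 2
Reactants: 4
Product: 5 (2R,3S,4S,5S,6R)-2-[(2R)-but-3-en-2-yl]-6-(iodomethyl)-3,5-dimethyloxan-4-ol
Conditions: I2 (1 equiv), NaHCO3, MeCN, −20 → 0 °C
Reagents that add atoms: iodine (I-I)
Why: 6-exo iodoetherification through a chair: the C7 hydroxyl (anti to the C8 methyl) adds to the C10 vinyl group, because that chair has the C6 side chain, C8 methyl and C9 hydroxyl equatorial and only the C10 methyl axial, whereas closure of the C9 hydroxyl onto the other vinyl group needs an all-cis ring with a 1,3-diaxial pair. This choice between diastereotopic ends makes C8 stereogenic with the target configuration; the iodomethyl carbon (expected 2,6-cis) is erased in step 4.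

Step 3
Reactants: 5; 6 N-methoxy-N-methylprop-2-enamide
Product: 7 (2E,4R)-4-[(2R,3S,4S,5S,6R)-4-hydroxy-6-(iodomethyl)-3,5-dimethyloxan-2-yl]-N-methoxy-N-methylpent-2-enamide
Conditions: RuCl2(H2IMes)(=CH-C6H4-2-Oi-Pr) (second-generation Hoveyda–Grubbs catalyst, cat.), 6 (3 equiv), CH2Cl2, 40 °C
Reagents that add atoms: none
Why: Cross-metathesis of the only alkene in 5 with an acrylamide gives the (E)-enamide under thermodynamic control; free hydroxyl and primary iodide are tolerated. C5 comes from the crotyl unit, whose terminal methylene is exchanged for the C4–C3 unit of the acrylamide, and the alkene is now electron-poor enough to survive later ozonolyses.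

Step 4
Reactants: 7
Product: 8 (2E,4R,5R,6S,7R,8R)-5,7-dihydroxy-N-methoxy-N,4,6,8-tetramethyldeca-2,9-dienamide
Conditions: Zn dust, EtOH, 75 °C
Reagents that add atoms: none
Why: Zinc insertion into the C–I bond and β-elimination of the ring alkoxide (Boord-type reductive ring opening) return the C7 hydroxyl and the C10 vinyl group; the conjugated amide is inert to zinc in ethanol.

Step 5
Reactants: 8
Product: 9 7,9-O-isopropylidene derivative of 8 (2,2-dimethyl-1,3-dioxane over O7 and O9; (E)-N-methoxy-N-methyl enamide at C3–C5; vinyl group on C10)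
Conditions: Me2C(OMe)2, PPTS (cat.), CH2Cl2, rt
Reagents that add atoms: 2,2-dimethoxypropane (COC(C)(C)OC)
Why: Acid-catalysed transketalisation of the anti-1,3-diol; one group protects both hydroxyls and will leave in the single acid step at the end.

Step 6
Reactants: 9
Product: 11 C11 primary alcohol (9 with the C10 vinyl group replaced by CH2OH), via C11 aldehyde 10 (not isolated)
Conditions: O3, CH2Cl2/MeOH, Sudan Red 7B (indicator), −78 °C; then NaBH4, −78 → 0 °C
Reagents that add atoms: ozone ([O-][O+]=O)
Why: Ozonolysis with reductive work-up; the monosubstituted alkene reacts far faster than the acyl-substituted C4=C5 bond, and the indicator marks the end point. The aldehyde is reduced cold before C10 can epimerise.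

Step 7
Reactants: 11; 2 but-3-en-2-yl acetate
Product: 12 C11 homoallylic alcohol (11S hydroxyl and 12S methyl anti; vinyl group on C12; otherwise as 11)
Conditions: [Ir(cod)Cl]2 (cat.), (S)-SEGPHOS, 4-cyano-3-nitrobenzoic acid, Cs2CO3 (substoichiometric), THF, H2O (additive), 70 °C
Reagents that add atoms: none
Why: The same transfer-hydrogenative anti-crotylation, now on an α-stereogenic primary alcohol: the chair transition state sets C11/C12 anti and the ligand antipode sets C11 syn to the C10 methyl, which is also the Felkin–Anh preference of the C11 carbonyl, so catalyst and substrate reinforce each other. Dehydrogenation and addition both take place at iridium, so no α-stereogenic aldehyde accumulates and C10 is guarded.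

Step 8
Reactants: 12
Product: 13 11-O-triethylsilyl ether of 12
Conditions: Et3SiOTf, 2,6-lutidine, CH2Cl2, −78 °C
Reagents that add atoms: triethylsilyl trifluoromethanesulfonate (CC[Si](CC)(CC)OS(=O)(=O)C(F)(F)F)
Why: Silylation of the hindered secondary alcohol under buffered conditions that leave the acetonide intact; the group is acid-labile for the final global deprotection.

Step 9
Reactants: 13
Product: 15 C13 primary alcohol (13 with the C12 vinyl group replaced by CH2OH), via C13 aldehyde 14 (not isolated)
Conditions: O3, CH2Cl2/MeOH, Sudan Red 7B (indicator), −78 °C; then NaBH4, −78 → 0 °C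
Reagents that add atoms: ozone ([O-][O+]=O)
Why: Selective ozonolysis and in situ reduction as in step 6.

Step 10
Reactants: 15; 16 4-vinyl-1,3-dioxolan-2-one (racemic)
Product: 17 C13,C18 diol (13R hydroxyl; C14 bears CH2OH and a vinyl group; C13/C14 anti; otherwise as 15)
Conditions: [Ir(cod)Cl]2 (cat.), (R)-SEGPHOS, 4-cyano-3-nitrobenzoic acid, K3PO4 (cat.), THF, 70 °C
Reagents that add atoms: none
Why: Iridium-catalysed anti-(hydroxymethyl)allylation from the alcohol oxidation level: ionisation of the vinyl carbonate with loss of CO2 gives a (hydroxymethyl)allyl iridium species that adds through the same chair to the carbonyl generated at the metal, setting C13/C14 anti. The ligand sets C13 syn to the C12 methyl, which is the Felkin–Anh preference as well, and C18 arrives as a free primary alcohol.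

Step 11
Reactants: 17
Product: 18 13,18-O-isopropylidene derivative of 17
Conditions: Me2C(OMe)2, PPTS (cat.), CH2Cl2, 0 °C
Reagents that add atoms: 2,2-dimethoxypropane (COC(C)(C)OC)
Why: Acetonide formation on the only free 1,3-diol; brief cold treatment spares the triethylsilyl ether.

Step 12
Reactants: 18
Product: 19 C15 aldehyde (18 with the C14 vinyl group replaced by CHO)
Conditions: O3, CH2Cl2, Sudan Red 7B (indicator), −78 °C; then PPh3
Reagents that add atoms: ozone ([O-][O+]=O)
Why: Selective ozonolysis as before, with neutral phosphine work-up so that the α-stereogenic aldehyde (C14) is isolated without base and used at once.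

Step 13
Reactants: 19; 20 ethyl 2-[bis(2,2,2-trifluoroethoxy)phosphoryl]propanoate
Product: 21 ethyl (15Z)-enoate (chain extended to C14–CH=C(CH3)–CO2Et; C17 is the ester carbon)
Conditions: KN(SiMe3)2, 18-crown-6, THF, −78 °C
Reagents that add atoms: none
Why: Still–Gennari olefination: the electron-poor phosphonate under dissociating conditions eliminates fast from the kinetically favoured adduct and gives the (Z)-trisubstituted enoate, with C14 and C17 cis. The preformed phosphonate anion at −78 °C limits epimerisation at C14.

Step 14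
Reactants: 21
Product: 22 (4E)-enal and (15Z)-allylic alcohol (C3 is CHO; C17 is CH2OH)
Conditions: i-Bu2AlH (excess), CH2Cl2, −78 °C; then MeOH, aq. KNaC4H4O6
Reagents that add atoms: none
Why: One hydride reagent does two jobs: the N-methoxy-N-methylamide stops at a chelated tetrahedral intermediate that gives the aldehyde on work-up, while the ester is reduced fully to the allylic alcohol. The two chain ends are thereby differentiated without extra protecting groups.

Step 15
Reactants: 22; 20 ethyl 2-[bis(2,2,2-trifluoroethoxy)phosphoryl]propanoate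
Product: 23 ethyl (2Z,4E)-2-methyldienoate carrying the free (15Z)-allylic alcohol at C17
Conditions: KN(SiMe3)2, 18-crown-6, 20 (excess), THF, −78 °C
Reagents that add atoms: none
Why: A second Still–Gennari olefination, on the (E)-enal, gives the (2Z,4E)-dienoate; the spectator alkoxide only consumes an extra equivalent of base.

Step 16
Reactants: 23
Product: 24 ethyl (2Z,4E,15Z) dienoate aldehyde (C17 is CHO; fully protected C1–C17 chain)
Conditions: MnO2, CH2Cl2, rt
Reagents that add atoms: none
Why: Allylic oxidation with MnO2 is neutral and leaves the (Z) geometry and the dienoate untouched; the enal is used directly in step 25.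

Step 17
Reactants: 25 methyl 2-methyl-3-oxobutanoate
Product: 26 methyl 2-methyl-3-(trimethylsilyloxy)but-2-enoate (E/Z mixture)
Conditions: Me3SiCl, Et3N, hexane, rt
Reagents that add atoms: chlorotrimethylsilane (C[Si](C)(C)Cl)
Why: O-silylation of the β-keto ester enol.

Step 18
Reactants: 26
Product: 27 1-methoxy-2-methyl-1,3-bis(trimethylsilyloxy)buta-1,3-diene
Conditions: LiN(i-Pr)2, THF, −78 °C; then Me3SiCl
Reagents that add atoms: chlorotrimethylsilane (C[Si](C)(C)Cl)
Why: γ-Deprotonation to the dienolate and O-silylation give the vinylketene acetal.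

Step 19
Reactants: 27; 28 2,6-dichlorocyclohexa-2,5-diene-1,4-dione
Product: 30 2-chloro-6,8-dihydroxy-7-methylnaphthalene-1,4-dione, via chloro cycloadduct 29 (not isolated)
Conditions: THF, −30 °C → rt; then SiO2 or 1 M aq. HCl
Reagents that add atoms: none
Why: Diels–Alder reaction of a vinylketene acetal with a halogenated quinone: the nucleophilic CH2 terminus of the diene bonds to the unsubstituted carbon and the acetal carbon to the chlorine-bearing carbon, so the new peri hydroxyl (C8) ends next to the carbonyl flanked by the remaining chlorine (C2). Loss of HCl and methanol aromatises the ring without an oxidant.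

Step 20
Reactants: 30
Product: 31 2-chloro-6,8-bis(methoxymethoxy)-7-methylnaphthalene-1,4-dione
Conditions: MeOCH2Cl, i-Pr2NEt, CH2Cl2, 0 → 40 °C
Reagents that add atoms: chloromethyl methyl ether (COCCl)
Why: Williamson-type acetalisation of both phenols; the methoxymethyl ethers later stabilise the C5 aryllithium by coordination and leave in the final acid step.

Step 21
Reactants: 31
Product: 33 2-chloro-1,4-dimethoxy-6,8-bis(methoxymethoxy)-7-methylnaphthalene, via chloro hydroquinone 32 (not isolated)
Conditions: Na2S2O4, EtOAc/H2O; then Me2SO4, K2CO3, acetone, 56 °C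
Reagents that add atoms: dimethyl sulfate (COS(=O)(=O)OC)
Why: Reductive methylation: dithionite gives the hydroquinone, which is O-methylated before it can reoxidise.

Step 22
Reactants: 33
Product: 35 1,4-dimethoxy-6,8-bis(methoxymethoxy)-7-methylnaphthalen-2-amine, via diphenylmethylidene imine 34 (not isolated)
Conditions: Ph2C=NH, Pd2(dba)3 (cat.), XPhos, NaOt-Bu, toluene, 100 °C; then NH2OH·HCl, NaOAc, MeOH, rt
Reagents that add atoms: benzophenone imine (N=C(c1ccccc1)c1ccccc1)
Why: Buchwald–Hartwig amination of the aryl chloride with an ammonia surrogate that tolerates the ortho methoxy group; buffered transimination releases the amine without touching the acetals. The nitrogen position is fixed by the chlorine placed in step 19.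

Step 23
Reactants: 35
Product: 36 prop-2-enyl N-[1,4-dimethoxy-6,8-bis(methoxymethoxy)-7-methylnaphthalen-2-yl]carbamate
Conditions: CH2=CHCH2OCOCl, pyridine, CH2Cl2, 0 °C
Reagents that add atoms: allyl chloroformate (C=CCOC(Cl)=O)
Why: N-acylation; the carbamate stops air oxidation of the aminonaphthalene, lowers the reactivity of its ring towards bromine and is later removed under neutral conditions.

Step 24
Reactants: 36
Product: 37 prop-2-enyl N-[5-bromo-1,4-dimethoxy-6,8-bis(methoxymethoxy)-7-methylnaphthalen-2-yl]carbamate
Conditions: NBS, MeCN, 0 °C, dark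
Reagents that add atoms: N-bromosuccinimide (O=C1CCC(=O)N1Br)
Why: Electrophilic aromatic bromination at C5, the α-position that is ortho to the C6 ether and para to the C8 ether; C3 is only ortho to the weaker carbamate donor and to a methoxy group twisted out of conjugation.

Step 25
Reactants: 37; 24
Product: 39 C17 carbinol joining the chain to arene C5 (both C17 epimers; ethyl ester, acetonides, silyl ether and carbamate intact), via dilithiated arene 38 (not isolated)
Conditions: MeLi (1 equiv), THF, −78 °C; t-BuLi (2 equiv), −78 °C; then 24, −78 °C; aq. NH4Cl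
Reagents that add atoms: none
Why: N–H deprotonation followed by bromine–lithium exchange gives an aryllithium held by the neighbouring methoxymethyl ether; it adds 1,2 to the hindered α-methyl enal much faster than to the conjugated ester. The new C17 centre is uncontrolled and is removed in step 27.

Step 26
Reactants: 39
Product: 40 C1 carboxylic acid of 39
Conditions: LiOH, THF/MeOH/H2O, 40 °C; then aq. NaH2PO4
Reagents that add atoms: lithium hydroxide ([Li+].[OH-])
Why: Saponification is done while C17 is still a carbinol, so no enone or activated C14–H is exposed to hydroxide; the allyl carbamate, acetals and silyl ether tolerate it.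

Step 27
Reactants: 40
Product: 41 C17 ketone (keto acid)
Conditions: Dess–Martin periodinane, NaHCO3, CH2Cl2, 0 °C → rt
Reagents that add atoms: none
Why: Dess–Martin oxidation of the allylic, benzylic alcohol under buffered conditions converges both epimers on the aryl (Z)-enone without acid or base strong enough to isomerise it.

Step 28
Reactants: 41
Product: 42 amino keto acid (free C2 amine and C1 acid)
Conditions: Pd(PPh3)4 (cat.), 5,5-dimethylcyclohexane-1,3-dione, THF, rt
Reagents that add atoms: none
Why: Zerovalent palladium ionises the allyl carbamate; the soft carbon nucleophile traps the allyl group and the carbamic acid loses CO2. The scavenger does not add to the enone.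

Step 29
Reactants: 42
Product: 43 protected macrolactam (23-membered; 7,9- and 13,18-acetonides, 11-O-triethylsilyl, 6,8-bis(methoxymethyl) ethers, 1,4-dimethoxy)
Conditions: BOP-Cl, i-Pr2NEt, toluene, 80 °C, slow addition to high dilution
Reagents that add atoms: none
Why: Macrolactamisation through the mixed phosphinic anhydride, a standard closure for anilide ansa rings; the electron-rich naphthylamine is a competent nucleophile and high dilution suppresses oligomers.

Step 30
Reactants: 43
Product: 44 protected macrolactam naphthoquinone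
Conditions: (NH4)2Ce(NO3)6, MeCN/H2O, 0 °C
Reagents that add atoms: water (O)
Why: Oxidative demethylation of the 1,4-dimethoxy ring to the 2-amido-1,4-quinone; only this ring has a para-dioxygen pattern. Partial loss of acid-labile groups here is harmless because they all come off in the next step.

Step 31
Reactants: 44
Product: 45 pentaol (free hydroxyls at C7, C9, C11, C13 and C18, free C6 and C8 phenols)
Conditions: 3 M aq. HCl, THF, rt
Reagents that add atoms: none
Why: Acid hydrolysis removes both acetonides, the triethylsilyl ether and the two carbonyl-activated aryl methoxymethyl ethers at once; no alcohol co-solvent is used, so a hemiketal of the C17 ketone cannot be trapped as a mixed ketal.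

Step 32
Reactants: 45
Product: 48 target compound CNP0507423.4, via C18 aldehyde 46 (not isolated), via lactol 47 (not isolated)
Conditions: TEMPO (cat.), PhI(OAc)2, CH2Cl2/pH 7 buffer, rt
Reagents that add atoms: none
Why: Oxoammonium oxidation selects the one primary alcohol; the aldehyde is trapped by the C11 hydroxyl as the only possible six-membered lactol, which is oxidised to the δ-lactone. The lactone places the substituents on C11, C12, C13 and C14 all trans and equatorial, so any equilibration at C14 favours the target configuration.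

## Compound list

1 | 2-methylpropane-1,3-diol | CC(CO)CO | starting material
2 | but-3-en-2-yl acetate (racemic) | CC(OC(C)=O)C=C | starting material
3 | (3R,4R)-2,4-dimethylhex-5-ene-1,3-diol, both C2 epimers (not isolated) | C=C[C@@H](C)[C@@H](O)C(C)CO | intermediate
4 | (3R,4R,6R,7R)-3,5,7-trimethylnona-1,8-diene-4,6-diol | C=C[C@@H](C)[C@@H](O)C(C)[C@H](O)[C@H](C)C=C | intermediate
5 | (2R,3S,4S,5S,6R)-2-[(2R)-but-3-en-2-yl]-6-(iodomethyl)-3,5-dimethyloxan-4-ol | C=C[C@@H](C)[C@H]1O[C@@H](CI)[C@@H](C)[C@@H](O)[C@@H]1C | intermediate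
6 | N-methoxy-N-methylprop-2-enamide | C=CC(=O)N(C)OC | starting material
7 | (2E,4R)-4-[(2R,3S,4S,5S,6R)-4-hydroxy-6-(iodomethyl)-3,5-dimethyloxan-2-yl]-N-methoxy-N-methylpent-2-enamide | CON(C)C(=O)/C=C/[C@@H](C)[C@H]1O[C@@H](CI)[C@@H](C)[C@@H](O)[C@@H]1C | intermediate
8 | (2E,4R,5R,6S,7R,8R)-5,7-dihydroxy-N-methoxy-N,4,6,8-tetramethyldeca-2,9-dienamide | CON(C)C(=O)/C=C/[C@@H](C)[C@@H](O)[C@@H](C)[C@H](O)[C@H](C)C=C | intermediate
9 | 7,9-O-isopropylidene derivative of 8 | CON(C)C(=O)/C=C/[C@@H](C)[C@H]1OC(C)(C)O[C@H]([C@H](C)C=C)[C@@H]1C | intermediate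
10 | C11 aldehyde (9 with the C10 vinyl group replaced by CHO; not isolated) | CON(C)C(=O)/C=C/[C@@H](C)[C@H]1OC(C)(C)O[C@H]([C@H](C)C=O)[C@@H]1C | intermediate
11 | C11 primary alcohol (9 with the C10 vinyl group replaced by CH2OH) | CON(C)C(=O)/C=C/[C@@H](C)[C@H]1OC(C)(C)O[C@H]([C@H](C)CO)[C@@H]1C | intermediate
12 | C11 homoallylic alcohol (11S-OH, 12S-CH3, vinyl on C12) | CON(C)C(=O)/C=C/[C@@H](C)[C@H]1OC(C)(C)O[C@H]([C@H](C)[C@@H](O)[C@@H](C)C=C)[C@@H]1C | intermediate
13 | 11-O-triethylsilyl ether of 12 | CON(C)C(=O)/C=C/[C@@H](C)[C@H]1OC(C)(C)O[C@H]([C@H](C)[C@@H](O[Si](CC)(CC)CC)[C@@H](C)C=C)[C@@H]1C | intermediate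
14 | C13 aldehyde (13 with the C12 vinyl group replaced by CHO; not isolated) | CON(C)C(=O)/C=C/[C@@H](C)[C@H]1OC(C)(C)O[C@H]([C@H](C)[C@@H](O[Si](CC)(CC)CC)[C@@H](C)C=O)[C@@H]1C | intermediate
15 | C13 primary alcohol (13 with the C12 vinyl group replaced by CH2OH) | CON(C)C(=O)/C=C/[C@@H](C)[C@H]1OC(C)(C)O[C@H]([C@H](C)[C@@H](O[Si](CC)(CC)CC)[C@@H](C)CO)[C@@H]1C | intermediate
16 | 4-vinyl-1,3-dioxolan-2-one (racemic) | C=CC1COC(=O)O1 | starting material
17 | C13,C18 diol (13R-OH; C14 bears CH2OH and vinyl; C13/C14 anti) | CON(C)C(=O)/C=C/[C@@H](C)[C@H]1OC(C)(C)O[C@H]([C@H](C)[C@@H](O[Si](CC)(CC)CC)[C@@H](C)[C@H](O)[C@H](CO)C=C)[C@@H]1C | intermediate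
18 | 13,18-O-isopropylidene derivative of 17 | CON(C)C(=O)/C=C/[C@@H](C)[C@H]1OC(C)(C)O[C@H]([C@H](C)[C@@H](O[Si](CC)(CC)CC)[C@@H](C)[C@@H]2OC(C)(C)OC[C@@H]2C=C)[C@@H]1C | intermediate
19 | C15 aldehyde (18 with the C14 vinyl group replaced by CHO) | CON(C)C(=O)/C=C/[C@@H](C)[C@H]1OC(C)(C)O[C@H]([C@H](C)[C@@H](O[Si](CC)(CC)CC)[C@@H](C)[C@@H]2OC(C)(C)OC[C@@H]2C=O)[C@@H]1C | intermediate
20 | ethyl 2-[bis(2,2,2-trifluoroethoxy)phosphoryl]propanoate | CCOC(=O)C(C)P(=O)(OCC(F)(F)F)OCC(F)(F)F | starting material
21 | ethyl (15Z)-enoate (C14–CH=C(CH3)–CO2Et; C3 N-methoxy-N-methylamide) | CON(C)C(=O)/C=C/[C@@H](C)[C@H]1OC(C)(C)O[C@H]([C@H](C)[C@@H](O[Si](CC)(CC)CC)[C@@H](C)[C@@H]2OC(C)(C)OC[C@@H]2/C=C(/C)C(=O)OCC)[C@@H]1C | intermediate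
22 | (4E)-enal with (15Z)-allylic alcohol (C3 CHO; C17 CH2OH) | O=C/C=C/[C@@H](C)[C@H]1OC(C)(C)O[C@H]([C@H](C)[C@@H](O[Si](CC)(CC)CC)[C@@H](C)[C@@H]2OC(C)(C)OC[C@@H]2/C=C(/C)CO)[C@@H]1C | intermediate
23 | ethyl (2Z,4E)-2-methyldienoate with (15Z)-allylic alcohol at C17 | CCOC(=O)C(\C)=C/C=C/[C@@H](C)[C@H]1OC(C)(C)O[C@H]([C@H](C)[C@@H](O[Si](CC)(CC)CC)[C@@H](C)[C@@H]2OC(C)(C)OC[C@@H]2/C=C(/C)CO)[C@@H]1C | intermediate
24 | ethyl (2Z,4E,15Z) dienoate aldehyde (C17 CHO) | CCOC(=O)C(\C)=C/C=C/[C@@H](C)[C@H]1OC(C)(C)O[C@H]([C@H](C)[C@@H](O[Si](CC)(CC)CC)[C@@H](C)[C@@H]2OC(C)(C)OC[C@@H]2/C=C(/C)C=O)[C@@H]1C | intermediate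
25 | methyl 2-methyl-3-oxobutanoate | COC(=O)C(C)C(C)=O | starting material
26 | methyl 2-methyl-3-(trimethylsilyloxy)but-2-enoate (E/Z mixture) | COC(=O)C(C)=C(C)O[Si](C)(C)C | intermediate
27 | 1-methoxy-2-methyl-1,3-bis(trimethylsilyloxy)buta-1,3-diene | COC(O[Si](C)(C)C)=C(C)C(=C)O[Si](C)(C)C | intermediate
28 | 2,6-dichlorocyclohexa-2,5-diene-1,4-dione | O=C1C=C(Cl)C(=O)C(Cl)=C1 | starting material
29 | 2,8a-dichloro-8-methoxy-7-methyl-6,8-bis(trimethylsilyloxy)-4a,5,8,8a-tetrahydronaphthalene-1,4-dione (racemic; not isolated) | O=C1C(Cl)=CC(=O)C2CC(O[Si](C)(C)C)=C(C)C(OC)(O[Si](C)(C)C)C12Cl | intermediate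
30 | 2-chloro-6,8-dihydroxy-7-methylnaphthalene-1,4-dione | O=C1C=C(Cl)C(=O)c2c(O)c(C)c(O)cc12 | intermediate
31 | 2-chloro-6,8-bis(methoxymethoxy)-7-methylnaphthalene-1,4-dione | O=C1C=C(Cl)C(=O)c2c(OCOC)c(C)c(OCOC)cc12 | intermediate
32 | 2-chloro-6,8-bis(methoxymethoxy)-7-methylnaphthalene-1,4-diol (not isolated) | Oc1cc(Cl)c(O)c2c(OCOC)c(C)c(OCOC)cc12 | intermediate
33 | 2-chloro-1,4-dimethoxy-6,8-bis(methoxymethoxy)-7-methylnaphthalene | COc1cc(Cl)c(OC)c2c(OCOC)c(C)c(OCOC)cc12 | intermediate
34 | N-(diphenylmethylidene)-1,4-dimethoxy-6,8-bis(methoxymethoxy)-7-methylnaphthalen-2-amine (not isolated) | COc1cc(N=C(c2ccccc2)c2ccccc2)c(OC)c2c(OCOC)c(C)c(OCOC)cc12 | intermediate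
35 | 1,4-dimethoxy-6,8-bis(methoxymethoxy)-7-methylnaphthalen-2-amine | COc1cc(N)c(OC)c2c(OCOC)c(C)c(OCOC)cc12 | intermediate
36 | prop-2-enyl N-[1,4-dimethoxy-6,8-bis(methoxymethoxy)-7-methylnaphthalen-2-yl]carbamate | COc1cc(NC(=O)OCC=C)c(OC)c2c(OCOC)c(C)c(OCOC)cc12 | intermediate
37 | prop-2-enyl N-[5-bromo-1,4-dimethoxy-6,8-bis(methoxymethoxy)-7-methylnaphthalen-2-yl]carbamate | COc1cc(NC(=O)OCC=C)c(OC)c2c(OCOC)c(C)c(OCOC)c(Br)c12 | intermediate
38 | N,5-dilithio derivative of 37 with lithium in place of bromine (not isolated) | [Li]N(C(=O)OCC=C)c1cc(OC)c2c([Li])c(OCOC)c(C)c(OCOC)c2c1OC | intermediate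
39 | C17 carbinol joining chain and arene C5 (both C17 epimers) | CCOC(=O)C(\C)=C/C=C/[C@@H](C)[C@H]1OC(C)(C)O[C@H]([C@H](C)[C@@H](O[Si](CC)(CC)CC)[C@@H](C)[C@@H]2OC(C)(C)OC[C@@H]2/C=C(/C)C(O)c2c(OCOC)c(C)c(OCOC)c3c(OC)c(NC(=O)OCC=C)cc(OC)c23)[C@@H]1C | intermediate
40 | C1 carboxylic acid of 39 | OC(=O)C(\C)=C/C=C/[C@@H](C)[C@H]1OC(C)(C)O[C@H]([C@H](C)[C@@H](O[Si](CC)(CC)CC)[C@@H](C)[C@@H]2OC(C)(C)OC[C@@H]2/C=C(/C)C(O)c2c(OCOC)c(C)c(OCOC)c3c(OC)c(NC(=O)OCC=C)cc(OC)c23)[C@@H]1C | intermediate
41 | C17 ketone (keto acid, N-allyloxycarbonyl) | OC(=O)C(\C)=C/C=C/[C@@H](C)[C@H]1OC(C)(C)O[C@H]([C@H](C)[C@@H](O[Si](CC)(CC)CC)[C@@H](C)[C@@H]2OC(C)(C)OC[C@@H]2/C=C(/C)C(=O)c2c(OCOC)c(C)c(OCOC)c3c(OC)c(NC(=O)OCC=C)cc(OC)c23)[C@@H]1C | intermediate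
42 | amino keto acid (seco acid) | OC(=O)C(\C)=C/C=C/[C@@H](C)[C@H]1OC(C)(C)O[C@H]([C@H](C)[C@@H](O[Si](CC)(CC)CC)[C@@H](C)[C@@H]2OC(C)(C)OC[C@@H]2/C=C(/C)C(=O)c2c(OCOC)c(C)c(OCOC)c3c(OC)c(N)cc(OC)c23)[C@@H]1C | intermediate
43 | protected 23-membered macrolactam (1,4-dimethoxynaphthalene) | C/C1=C/C=C/[C@@H](C)[C@H]2OC(C)(C)O[C@H]([C@H](C)[C@@H](O[Si](CC)(CC)CC)[C@@H](C)[C@@H]3OC(C)(C)OC[C@@H]3/C=C(/C)C(=O)c3c(OCOC)c(C)c(OCOC)c4c(OC)c(NC1=O)cc(OC)c34)[C@@H]2C | intermediate
44 | protected macrolactam naphthoquinone | C/C1=C/C=C/[C@@H](C)[C@H]2OC(C)(C)O[C@H]([C@H](C)[C@@H](O[Si](CC)(CC)CC)[C@@H](C)[C@@H]3OC(C)(C)OC[C@@H]3/C=C(/C)C(=O)c3c(OCOC)c(C)c(OCOC)c4c3C(=O)C=C(NC1=O)C4=O)[C@@H]2C | intermediate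
45 | pentaol (open hydroxy form of the lactone; free phenols) | C/C1=C/C=C/[C@@H](C)[C@@H](O)[C@@H](C)[C@H](O)[C@H](C)[C@@H](O)[C@@H](C)[C@H](O)[C@H](CO)/C=C(/C)C(=O)c2c(O)c(C)c(O)c3c2C(=O)C=C(NC1=O)C3=O | intermediate
46 | C18 aldehyde of 45 (not isolated) | C/C1=C/C=C/[C@@H](C)[C@@H](O)[C@@H](C)[C@H](O)[C@H](C)[C@@H](O)[C@@H](C)[C@H](O)[C@H](C=O)/C=C(/C)C(=O)c2c(O)c(C)c(O)c3c2C(=O)C=C(NC1=O)C3=O | intermediate
47 | C18 lactol closed on O11 (both anomers; not isolated) | C/C1=C/C=C/[C@@H](C)[C@@H](O)[C@@H](C)[C@H](O)[C@H](C)[C@H]2OC(O)[C@H](/C=C(/C)C(=O)c3c(O)c(C)c(O)c4c3C(=O)C=C(NC1=O)C4=O)[C@@H](O)[C@@H]2C | intermediate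
48 | CNP0507423.4 (6R,7R,8R,9S,10S,11R,12S,13S,14R; 2Z,4E,15Z) | C/C1=C/C=C/[C@@H](C)[C@@H](O)[C@@H](C)[C@H](O)[C@H](C)[C@H]2OC(=O)[C@H](/C=C(/C)C(=O)c3c(O)c(C)c(O)c4c3C(=O)C=C(NC1=O)C4=O)[C@@H](O)[C@@H]2C | target

## Step count and least certain steps

Total: 32 steps. Longest linear sequence: 24 steps (steps 1–16 and 25–32, from 1). The arene branch is 8 steps (17–24).

**Step 1 (key step).** The most likely failures are incomplete second crotylation, leaving mono-adduct 3, and erosion of anti selectivity at 70 °C, giving diastereomers that are hard to separate from 4. Fallback: the two additions are done one at a time. 1 is monosilylated to 3-[(tert-butyldimethylsilyl)oxy]-2-methylpropan-1-ol F1, which is crotylated once under the same iridium catalysis to (3R,4R)-1-[(tert-butyldimethylsilyl)oxy]-2,4-dimethylhex-5-en-3-ol F2 and purified. Bu4NF then releases mono-adduct 3, which is isolated and crotylated a second time to 4. This gives up the two-directional economy but lets each addition be optimised and purified separately, and the route is rejoined at 4.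

**Step 10.** β-Elimination of the silyloxy group or epimerisation at C12 may compete while C13 is at the carbonyl oxidation level, and the functionalised allyl donor may transfer with poorer anti or facial selectivity next to an existing stereocentre. Fallback: an auxiliary-controlled aldol replaces the catalytic addition. 13 is ozonised with PPh3 work-up to give aldehyde 14 as an isolated compound. (R)-4-Benzyl-3-[(E)-but-2-enoyl]-1,3-oxazolidin-2-one F3, made from (R)-4-benzyl-1,3-oxazolidin-2-one and (E)-but-2-enoyl chloride, is converted with Bu2BOTf and Et3N into its boron dienolate, which adds at the α-carbon in an Evans syn aldol reaction to give the α-vinyl-β-hydroxy imide F4. With the acyl carbon as C18, this has the required C13 and C14 configuration. LiBH4 reduction removes the auxiliary and gives diol 17.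

**Step 24.** Bromination may go partly at C3 of the carbamate-bearing ring or add to the allyl group. Fallback: the nitrogen ring is deactivated before bromination. Amine 35 is converted with (CF3CO)2O into 2,2,2-trifluoro-N-[1,4-dimethoxy-6,8-bis(methoxymethoxy)-7-methylnaphthalen-2-yl]acetamide F5, whose nitrogen no longer activates C3. NBS then gives the 5-bromo trifluoroacetamide F6, K2CO3 in aqueous methanol frees 5-bromo-1,4-dimethoxy-6,8-bis(methoxymethoxy)-7-methylnaphthalen-2-amine F7, and allyl chloroformate returns the route at 37.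

**Step 25.** The (Z)-enal 24 may isomerise to the (E)-enal or be deprotonated at C14 by the basic aryllithium, and exchange may be incomplete at the hindered bromide. Fallback: acyl substitution replaces carbonyl addition, so no (Z)-enal has to meet a base. 24 is oxidised with NaClO2 (Pinnick conditions) to the (15Z)-enoic acid F8 and condensed with N,O-dimethylhydroxylamine to the C17 N-methoxy-N-methylamide F9. Aryllithium 38 is added to F9 to give the C17 keto ester F10 directly. LiOH hydrolysis of the C1 ester then gives keto acid 41, where the route is rejoined.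

**Step 29.** Intermolecular amide formation may outrun ring closure, and the activated (2Z)-dienoic acid may isomerise. Fallback: the ring is closed before the ketone is made, on a more flexible substrate. 40 is deallylated with Pd(PPh3)4 and 5,5-dimethylcyclohexane-1,3-dione to the amino hydroxy acid F11, which is lactamised under the same activation to the macrocyclic C17 carbinol F12. Dess–Martin oxidation of F12 gives 43.

**Step 32.** The transient β-hydroxy aldehyde 46 may lose water or epimerise at C14 before the lactol forms, and PhI(OAc)2 may attack the free phenols. Fallback: the lactone is made while the phenols and the quinone are still masked. 43 is treated with PPTS in methanol to remove only the two acetonides and the silyl ether, giving the pentaol F13 with methoxymethyl and methyl ethers intact. TEMPO and PhI(OAc)2 convert F13 into the δ-lactone F14, (NH4)2Ce(NO3)6 gives the quinone lactone F15, and brief aqueous HCl in MeCN removes the two activated methoxymethyl ethers to give 48.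

## Further compounds

F1 | step 1 | 3-[(tert-butyldimethylsilyl)oxy]-2-methylpropan-1-ol (racemic) | CC(CO)CO[Si](C)(C)C(C)(C)C
F2 | step 1 | (3R,4R)-1-[(tert-butyldimethylsilyl)oxy]-2,4-dimethylhex-5-en-3-ol (both C2 epimers) | C=C[C@@H](C)[C@@H](O)C(C)CO[Si](C)(C)C(C)(C)C
F3 | step 10 | (R)-4-benzyl-3-[(E)-but-2-enoyl]-1,3-oxazolidin-2-one | C/C=C/C(=O)N1[C@H](Cc2ccccc2)COC1=O
F4 | step 10 | syn aldol imide (13-OH, C14 vinyl, C18 acyl oxazolidinone) | CON(C)C(=O)/C=C/[C@@H](C)[C@H]1OC(C)(C)O[C@H]([C@H](C)[C@@H](O[Si](CC)(CC)CC)[C@@H](C)[C@H](O)[C@@H](C=C)C(=O)N2[C@H](Cc3ccccc3)COC2=O)[C@@H]1C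
F5 | step 24 | 2,2,2-trifluoro-N-[1,4-dimethoxy-6,8-bis(methoxymethoxy)-7-methylnaphthalen-2-yl]acetamide | COc1cc(NC(=O)C(F)(F)F)c(OC)c2c(OCOC)c(C)c(OCOC)cc12
F6 | step 24 | N-[5-bromo-1,4-dimethoxy-6,8-bis(methoxymethoxy)-7-methylnaphthalen-2-yl]-2,2,2-trifluoroacetamide | COc1cc(NC(=O)C(F)(F)F)c(OC)c2c(OCOC)c(C)c(OCOC)c(Br)c12
F7 | step 24 | 5-bromo-1,4-dimethoxy-6,8-bis(methoxymethoxy)-7-methylnaphthalen-2-amine | COc1cc(N)c(OC)c2c(OCOC)c(C)c(OCOC)c(Br)c12
F8 | step 25 | (15Z)-enoic acid at C17 (C1 ethyl ester) | CCOC(=O)C(\C)=C/C=C/[C@@H](C)[C@H]1OC(C)(C)O[C@H]([C@H](C)[C@@H](O[Si](CC)(CC)CC)[C@@H](C)[C@@H]2OC(C)(C)OC[C@@H]2/C=C(/C)C(=O)O)[C@@H]1C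
F9 | step 25 | C17 N-methoxy-N-methylamide (C1 ethyl ester) | CCOC(=O)C(\C)=C/C=C/[C@@H](C)[C@H]1OC(C)(C)O[C@H]([C@H](C)[C@@H](O[Si](CC)(CC)CC)[C@@H](C)[C@@H]2OC(C)(C)OC[C@@H]2/C=C(/C)C(=O)N(C)OC)[C@@H]1C
F10 | step 25 | C17 keto ester (ethyl ester of 41) | CCOC(=O)C(\C)=C/C=C/[C@@H](C)[C@H]1OC(C)(C)O[C@H]([C@H](C)[C@@H](O[Si](CC)(CC)CC)[C@@H](C)[C@@H]2OC(C)(C)OC[C@@H]2/C=C(/C)C(=O)c2c(OCOC)c(C)c(OCOC)c3c(OC)c(NC(=O)OCC=C)cc(OC)c23)[C@@H]1C
F11 | step 29 | amino hydroxy acid (C17 carbinol, both epimers) | OC(=O)C(\C)=C/C=C/[C@@H](C)[C@H]1OC(C)(C)O[C@H]([C@H](C)[C@@H](O[Si](CC)(CC)CC)[C@@H](C)[C@@H]2OC(C)(C)OC[C@@H]2/C=C(/C)C(O)c2c(OCOC)c(C)c(OCOC)c3c(OC)c(N)cc(OC)c23)[C@@H]1C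
F12 | step 29 | macrolactam C17 carbinol (both epimers) | C/C1=C/C=C/[C@@H](C)[C@H]2OC(C)(C)O[C@H]([C@H](C)[C@@H](O[Si](CC)(CC)CC)[C@@H](C)[C@@H]3OC(C)(C)OC[C@@H]3/C=C(/C)C(O)c3c(OCOC)c(C)c(OCOC)c4c(OC)c(NC1=O)cc(OC)c34)[C@@H]2C
F13 | step 32 | macrolactam pentaol with 1,4-dimethoxy and 6,8-bis(methoxymethyl) ethers intact | C/C1=C/C=C/[C@@H](C)[C@@H](O)[C@@H](C)[C@H](O)[C@H](C)[C@@H](O)[C@@H](C)[C@H](O)[C@H](CO)/C=C(/C)C(=O)c2c(OCOC)c(C)c(OCOC)c3c(OC)c(NC1=O)cc(OC)c23
F14 | step 32 | δ-lactone with 1,4-dimethoxy and 6,8-bis(methoxymethyl) ethers intact | C/C1=C/C=C/[C@@H](C)[C@@H](O)[C@@H](C)[C@H](O)[C@H](C)[C@H]2OC(=O)[C@H](/C=C(/C)C(=O)c3c(OCOC)c(C)c(OCOC)c4c(OC)c(NC1=O)cc(OC)c34)[C@@H](O)[C@@H]2C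
F15 | step 32 | quinone δ-lactone 6,8-bis(methoxymethyl) ether | C/C1=C/C=C/[C@@H](C)[C@@H](O)[C@@H](C)[C@H](O)[C@H](C)[C@H]2OC(=O)[C@H](/C=C(/C)C(=O)c3c(OCOC)c(C)c(OCOC)c4c3C(=O)C=C(NC1=O)C4=O)[C@@H](O)[C@@H]2C
A1 | alternative 1 | protected 23-membered (2Z,4E)-dienamide macrocycle | C/C1=C/C=C/[C@@H](C)[C@@H](O[Si](CC)(CC)CC)[C@@H](C)[C@H](O[Si](CC)(CC)CC)[C@H](C)[C@H]2OC(=O)[C@H](/C=C(/C)[C@H](O[Si](CC)(CC)CC)c3c(OC)c(C)c(OC)c4c(OC)c(NC1=O)cc(OC)c34)[C@@H](O[Si](CC)(CC)CC)[C@@H]2C
A2 | alternative 1 | 24-membered C4–SO2–C5 macrocyclic sulfone | C/C1=C/CS(=O)(=O)C[C@@H](C)[C@@H](O[Si](CC)(CC)CC)[C@@H](C)[C@H](O[Si](CC)(CC)CC)[C@H](C)[C@H]2OC(=O)[C@H](/C=C(/C)[C@H](O[Si](CC)(CC)CC)c3c(OC)c(C)c(OC)c4c(OC)c(NC1=O)cc(OC)c34)[C@@H](O[Si](CC)(CC)CC)[C@@H]2C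
A3 | alternative 2 | tert-butyl N-[8-hydroxy-1,4-dimethoxy-5-[(4-methoxyphenyl)methoxymethyl]-7-methyl-6-(triisopropylsilyloxy)naphthalen-2-yl]carbamate | COc1ccc(COCc2c(O[Si](C(C)C)(C(C)C)C(C)C)c(C)c(O)c3c(OC)c(NC(=O)OC(C)(C)C)cc(OC)c23)cc1
A4 | alternative 2 | tert-butyl N-[4-[1-diazo-3-[(4-methoxyphenyl)methoxy]-2-oxopropyl]-2,5-dimethoxyphenyl]carbamate | COc1ccc(COCC(=O)C(=[N+]=[N-])c2cc(OC)c(NC(=O)OC(C)(C)C)cc2OC)cc1
A5 | alternative 2 | triisopropyl(prop-1-ynyloxy)silane | CC#CO[Si](C(C)C)(C(C)C)C(C)C
A6 | alternative 3 | ortho-hydroxyaryl (Z)-enone ansa macrocycle | C/C1=C/C=C/[C@@H](C)[C@@H](O[Si](CC)(CC)CC)[C@@H](C)[C@H](O[Si](CC)(CC)CC)[C@H](C)[C@@H](O[Si](CC)(CC)CC)[C@@H](C)[C@H](O[Si](CC)(CC)CC)[C@H](CO[Si](CC)(CC)CC)/C=C(/C)C(=O)c2c(O)c(C)c(OC)c3c(OC)c(NC1=O)cc(OC)c23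
A7 | alternative 3 | 25-membered aryl (Z)-enoate macrolactone with iodide at arene C5 | C/C1=C/C=C/[C@@H](C)[C@@H](O[Si](CC)(CC)CC)[C@@H](C)[C@H](O[Si](CC)(CC)CC)[C@H](C)[C@@H](O[Si](CC)(CC)CC)[C@@H](C)[C@H](O[Si](CC)(CC)CC)[C@H](CO[Si](CC)(CC)CC)/C=C(/C)C(=O)Oc2c(I)c3c(OC)cc(NC1=O)c(OC)c3c(OC)c2C
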